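The constants give two dissolving solids and a partner that leaves by side product, decomposed reagent and target, so we follow the partner.

    solid substrate ⇌ dissolved substrate, rate k1*(cs1 - [dissolved substrate]) while solid is left; crystals form when [dissolved substrate] > cs1 (cs1 = 14 mM, k1 = 0.28 h⁻¹)
    solid reagent ⇌ partner, rate k2*(cs2 - [partner]) while solid is left; crystals form when [partner] > cs2 (cs2 = 2.3 mM, k2 = 0.47 h⁻¹)
    partner → side product (k3 = 0.13 h⁻¹)
    dissolved substrate + partner → target (k4 = 2.2 M⁻¹ h⁻¹)
    partner → decomposed reagent (k5 = 0.50 h⁻¹)

solid substrate 0.050 M; solid reagent 0.0350 M; time 8.0 d

- given per volume of solution although it is solid: solid substrate, solid reagent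
- at the start none of the solid substrate is in solution
- at the start none of the solid reagent is in solution
- dissolved substrate means what is dissolved; the solid is not counted in it
- run time (flask): 8.0 d

* amount of target at 8.0 d, in percent of the solid substrate charged
* concentration of dissolved substrate in solution at 50 h, in percent of saturation
* the change that raises the amount of target at 8.0 d, in percent of the solid substrate charged most ("none" if none brings more than 2 percentage points) (Monday's / Wednesday's / Saturday's / Friday's / none)
* amount of target at 8.0 d, in percent of the solid substrate charged, after Wednesday's

- Monday's: doubling the solubility in step 1, all else as stated
- Wednesday's: doubling the solubility in step 2, all else as stated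
- Saturday's: doubling the dissolution coefficient of step 1, all else as stated
- Friday's: doubling the dissolution coefficient of step 2, all else as stated

Dissolution of the solid substrate closes half its gap to saturation every 2.48 h, which is short beside 50 h. So we expect dissolved substrate in this flask at >99.9 % of saturation at that time.

The solid reagent dissolves into a solution that loses partner to side product and decomposed reagent at 0.630 h⁻¹ together. But the coupling with dissolved substrate, pseudo-first-order in partner at solubility 14 mM, takes it at 0.0308 h⁻¹, far slower.

So we carry the coupling share f, the fraction of partner that reaches target while dissolved substrate stands at 14 mM: 4.66 %.

With partner held where dissolving balances loss, the solid reagent passes through in about 2.31 d, within the run. So in this flask we reckon the target at 8.0 d, in percent of the solid substrate charged, as f times the charge ratio of solid reagent to solid substrate, 3.26 %.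

The dissolution coefficients and the reagent's solubility do not enter f, so we reckon Wednesday's at 3.26 %. Monday's raises f to 8.91 %, and we choose Monday's.

The forecast gives 3.05 %, 99.3 %, Monday's and 2.85 %. Its target and saturation figures stand lower than ours, and unlike our reckoning it puts Wednesday's below the flask, saying the change “only burns the reagent faster, during the substrate's dissolution lag, and slightly lowers the yield”.

The simulation gives 3.08 %, 99.3 %, Monday's with a gain of 2.8 percentage points, and 2.90 % after Wednesday's.

Wednesday's stands 0.18 points below this flask, the direction the forecast gave. Of the partner turned over in this flask, 4.40 % became target, near f. This flask has come to rest: at 80.0 d partner stands at 0 M and target at 3.08 %, the same as at the asked time, with solid substrate still at 68.9 % of its charge. A second flask with 0.088 M of solid reagent, all else as in this recipe, has the charge ratio 176 %, so f gives 8.20 %, and the target in that flask stands at 7.99 %.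

Its constants belong to no real substance; the flask was simulated.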